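When you read this flask at 10 d, read it against one number.

solid substrate 0.64 M; catalyst 15 mM; time 10 d

    solid substrate ⇌ starting material, rate k1*(cs1 - [starting material]) while solid is left; crystals form when [starting material] > cs1 (cs1 = 50 mM, k1 = 2.86 × 10⁻⁴ s⁻¹)
    starting material → intermediate (k2 = 9.44 × 10⁻⁶ s⁻¹)
    catalyst + intermediate → catalyst + product (k3 = 2.78 × 10⁻⁴ L mol⁻¹ s⁻¹)

- solid substrate is a solid; its amount is given per volume of the solution
- at the start none of the solid substrate is in solution
- starting material means what is dissolved; the solid is not counted in it
- run time (flask): 10 d

- delta: doubling the solubility in step 1, all else as stated
- eta: doubling the amount of catalyst, all else as stated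
- gamma: doubling the dissolution coefficient of step 1, all else as stated

- amount of product at 10 d, in percent of the solid substrate charged
- concentration of starting material in solution at 5.0 d, in percent of saturation
- the change that raises the amount of product at 10 d, in percent of the solid substrate charged most ("none" if none brings more than 2 percentage points) (delta / eta / gamma / none)
- amount of product at 10 d, in percent of the solid substrate charged, after delta

Dissolution is faster than the second step, so while solid is left, [starting material] holds a steady fraction of saturation, where what dissolves equals what reacts:

fraction of saturation = 2.86 × 10⁻⁴ s⁻¹ / (2.86 × 10⁻⁴ s⁻¹ + 9.44 × 10⁻⁶ s⁻¹) = 96.8%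

The solution therefore feeds the second step at a constant rate. Folding that into the charge gives N:

N = 9.44 × 10⁻⁶ s⁻¹ × 96.8% × 50 mM × 10 d / 0.64 M = 0.617

This is the feed number: the share of the charge that has passed the second step by the reading, provided solid lasts. It is less than one, so I expect solid to last.

One number is not enough, though. It counts what became intermediate, and product follows with a lag. With catalyst unchanged, the last step is pseudo-first-order, with time constant τ = 2.78 d, shorter than the run. Early on, product grows with the square of time; later, it trails the feed line by τ. Joining the two ends at time t:

y = N × (1 − (τ/t)(1 − e^(−t/τ))) = 0.617 × 0.730 = 45.0%

Doubling the solubility takes N to 1.23, more than the charge, so in that flask the feed cannot stay constant up to the reading, and my constant-feed figure of 90.0% is an overestimate. Doubling the catalyst leaves N as it is and halves τ, worth about 8.1 percentage points. Doubling the dissolution coefficient lifts N to 0.627. I pick delta.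

The forecast gives 44.8% of product, slightly below my 45.0%, 96.8% of saturation, the choice delta, and 81.7% after it, lower than my constant-feed figure: “Doubling the solubility doubles that feed rate until the solid runs out”.

The run gives 44.8%, 96.8%, delta and 81.7%. In this flask the amount of product has moved by 5 points at 9.16 d and at 10.8 d, so watch the clock when you sample. Against N = 61.7%, product plus intermediate in this flask stands at 61.4% at 10.0 d. Catalyst does not enter N, so the neighbour flask with 0.0037 M of catalyst has the same N. There, product is 20.7% and intermediate 40.8%, together 61.5%.

Its constants are made up; what happens was integrated by code.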